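**Plan**

Target: 8‑(1,1‑dimethylallyl)kaempferol; ring atoms carry flavone numbers (O1, C2–C4, C4a, C5–C8, C8a).
Feature: ring A (C4a, C5, C6, C7, C8, C8a) is a phloroglucinol whose three oxygens differ (ring ether on C8a, hydroxyls on C5 and C7). C8, between the oxygens of C7 and C8a, bears the quaternary carbon; C8 and that carbon are the α‑ and β‑carbons of 3,3‑dimethylpent‑4‑enoic acid.
Retrosynthesis: cut the three O–CH3 bonds, then C3–OH, then ring C (C4a–C4, C4–C3, O1–C2; carbonylative alkyne annulation), then C4a–I. Ring A is then cut at C4a–C8a, C5–C6 and C8–C8a (cyclobutenone plus methoxyacetylene), and the cyclobutenone into an alkylketene and a second methoxyacetylene.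
Forward: ring A is grown from a four‑membered ring, ring C is closed onto it with ring B already on the alkyne, and the C3 hydroxyl and the free phenols come last.
Stereochemistry: the target has no stereocentre and no stereogenic double bond; the sp3 centres of the cyclobutenone and of the pericyclic intermediates are racemic and vanish on aromatization.
Methyl is chosen for the ring A ethers: methoxyacetylene has no β‑hydrogen and cannot lose an alkene on heating, and methyl ethers are the easiest to cleave with a soft nucleophile, which the acid‑sensitive side chain demands.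

Key step: step 4

Assumption: compounds 1, 3 and 14 are catalogue chemicals; methoxyacetylene (bp 23 °C, polymerizes on storage) is made fresh in step 2 and kept as a cold toluene solution.

**Step 1**
Reactants: 1 3,3‑dimethylpent‑4‑enoic acid
Product: 2 3,3‑dimethylpent‑4‑enoyl chloride
Conditions: (COCl)2 (1.2 equiv), DMF (cat.), CH2Cl2, 0 °C → rt; distil
Reagents that add atoms: oxalyl chloride, O=C(Cl)C(=O)Cl
Why: Acid chloride formation through the Vilsmeier‑type chloroiminium species is routine for aliphatic acids, and the unconjugated monosubstituted alkene does not add HCl under these conditions.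

**Step 2**
Reactants: 3 2‑chloro‑1,1‑dimethoxyethane (chloroacetaldehyde dimethyl acetal)
Product: 5 methoxyacetylene, via sodium methoxyacetylide 4 (not isolated)
Conditions: NaNH2 (3.1 equiv), liquid NH3, −33 °C; evaporate NH3; sat. aq NaCl, −70 → 20 °C, distil into a −78 °C trap; store in toluene at −20 °C
Reagents that add atoms: none
Why: Twofold β‑elimination with sodium amide (loss of methanol, then of HCl) is the classical alkoxyacetylene preparation, the third equivalent of base holding the product as its acetylide until the cold aqueous quench.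

**Step 3**
Reactants: 2 3,3‑dimethylpent‑4‑enoyl chloride; 5 methoxyacetylene
Product: 7 rac‑3‑methoxy‑4‑(2‑methylbut‑3‑en‑2‑yl)cyclobut‑2‑en‑1‑one, via alkylketene 6 (not isolated)
Conditions: 5 (2.5 equiv), Et3N (1.2 equiv, slow addition), Et2O, 0 °C → rt, closed vessel
Reagents that add atoms: none
Why: Dehydrochlorination gives the aldoketene, whose carbonyl carbon is attacked by the nucleophilic CH terminus of the ynol ether in a regioselective ketene–alkyne [2+2] cycloaddition (the standard entry to 3‑alkoxycyclobutenones), the neopentyl‑type substituent slowing ketene dimerization and the C4 stereocentre arising as a racemate that the next step erases.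

**Step 4**
Reactants: 7 rac‑3‑methoxy‑4‑(2‑methylbut‑3‑en‑2‑yl)cyclobut‑2‑en‑1‑one; 5 methoxyacetylene
Product: 12 3,5‑dimethoxy‑2‑(2‑methylbut‑3‑en‑2‑yl)phenol, via vinylketene 8 (not isolated), via vinylcyclobutenone 9 (not isolated), via dienylketene 10 (not isolated), via cyclohexadienone 11 (not isolated)
Conditions: 5 (3 equiv), toluene, sealed tube, 80 → 110 °C; then KOH, MeOH, rt (cleaves any aryl ester formed from 12 and a ketene)
Reagents that add atoms: none
Why: Thermal conrotatory 4π opening of 7, the tert‑alkyl group turning outward, gives vinylketene 8, whose ketene carbon (the future C8a) is attacked by the CH terminus of methoxyacetylene in a [2+2] cycloaddition to give 9, forming C4a–C8a and C5–C6. A second, reversible 4π opening gives dienylketene 10, and ring A closes by a thermally allowed disrotatory 6π electrocyclization between C8a and C8 to dienone 11, which enolizes irreversibly to phenol 12. The closest known reaction is the Danheiser benzannulation of cyclobutenones with alkoxyacetylenes, applied here to a 3‑alkoxy‑4‑alkyl cyclobutenone. No stereocentre is set, since the sp3 centres of 7, 9 and 11 are racemic and disappear on aromatization. The one selectivity required is the regiochemistry of the ketene–ynol ether [2+2], and the matched polarization of the two partners secures it, so that the free hydroxyl lands on C8a, the methyl ethers on C5 and C7 and the quaternary carbon on C8 without an aryl–tert‑alkyl bond ever being made. Two further points support the step: methoxyacetylene cannot fragment to ketene by a retro‑ene path, and dienone 11 has an α‑hydrogen, so enolization should outrun a [3,3] shift of the 1,1‑dimethylallyl group.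

**Step 5**
Reactants: 12 3,5‑dimethoxy‑2‑(2‑methylbut‑3‑en‑2‑yl)phenol
Product: 13 2‑iodo‑3,5‑dimethoxy‑6‑(2‑methylbut‑3‑en‑2‑yl)phenol
Conditions: NIS (1.0 equiv), CH2Cl2, −40 → 0 °C, dark
Reagents that add atoms: N‑iodosuccinimide, O=C1CCC(=O)N1I
Why: Electrophilic aromatic iodination of a phloroglucinol‑type ring is far faster than attack of NIS on the unactivated vinyl group, and of the two free ring positions the one ortho to the hydroxyl (C4a) is the less hindered, because C6 lies between two methoxy groups, one of them pressed toward it by the tert‑alkyl neighbour.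

**Step 6**
Reactants: 13 2‑iodo‑3,5‑dimethoxy‑6‑(2‑methylbut‑3‑en‑2‑yl)phenol; 14 1‑ethynyl‑4‑methoxybenzene
Product: 17 5,7‑dimethoxy‑2‑(4‑methoxyphenyl)‑8‑(2‑methylbut‑3‑en‑2‑yl)‑4H‑chromen‑4‑one, via ynone 15 (not isolated), via enaminone 16 (not isolated)
Conditions: 14 (1.5 equiv), CO (5 bar), PdCl2(PPh3)2 (5 mol %), dppp (5 mol %), Et2NH (solvent), 60 °C
Reagents that add atoms: carbon monoxide, [C-]#[O+]
Why: Oxidative addition of zerovalent palladium to the C–I bond, CO insertion and copper‑free coupling of the acylpalladium with the terminal alkyne give ynone 15, Et2NH adds to it to give enaminone 16, and the phenol oxygen closes ring C by 6‑endo addition–elimination with loss of the amine (carbonylative Sonogashira annulation of an ortho‑iodophenol to a flavone), the enaminone path suppressing 5‑exo closure to an aurone.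

**Step 7**
Reactants: 17 5,7‑dimethoxy‑2‑(4‑methoxyphenyl)‑8‑(2‑methylbut‑3‑en‑2‑yl)‑4H‑chromen‑4‑one
Product: 20 3‑hydroxy‑5,7‑dimethoxy‑2‑(4‑methoxyphenyl)‑8‑(2‑methylbut‑3‑en‑2‑yl)‑4H‑chromen‑4‑one, via 3‑lithioflavone 18 (not isolated), via flavon‑3‑ylboronate 19 (not isolated)
Conditions: LiN(iPr)2 (1.3 equiv), THF, −78 °C; B(OMe)3 (3 equiv), −78 → 0 °C; AcOH, 30% H2O2, 0 °C → rt
Reagents that add atoms: hydrogen peroxide, OO
Why: The C3–H of a flavone (vinylic, next to the carbonyl, the only acidic site of 17) is removed by the amide base at −78 °C, the vinyllithium is trapped as the boronate and the C–B bond is oxidized by peroxide with 1,2‑migration to oxygen, a known lithiation–borylation–oxidation route from flavones to flavonols that leaves the isolated alkene untouched.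

**Step 8**
Reactants: 20 3‑hydroxy‑5,7‑dimethoxy‑2‑(4‑methoxyphenyl)‑8‑(2‑methylbut‑3‑en‑2‑yl)‑4H‑chromen‑4‑one
Product: 21 3,5,7‑trihydroxy‑2‑(4‑hydroxyphenyl)‑8‑(2‑methylbut‑3‑en‑2‑yl)‑4H‑chromen‑4‑one (CNP0284048.0)
Conditions: NaSEt (12 equiv), degassed DMF, 140 °C, argon; then 1 M HCl to pH 5, 0 °C
Reagents that add atoms: none
Why: Thiolate demethylation is an SN2 attack at methyl, all three ethers (C5, C7 and, through C2=C3, C4') are vinylogous esters of the C4 carbonyl and release stabilized phenoxides, and the basic medium spares the 1,1‑dimethylallyl group, which acid would cyclize onto the C7 hydroxyl.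

**Compound list**

1 | 3,3‑dimethylpent‑4‑enoic acid | C=CC(C)(C)CC(=O)O | starting material
2 | 3,3‑dimethylpent‑4‑enoyl chloride | C=CC(C)(C)CC(=O)Cl | intermediate
3 | 2‑chloro‑1,1‑dimethoxyethane | COC(CCl)OC | starting material
4 | sodium methoxyacetylide | [Na+].[C-]#COC | intermediate (not isolated)
5 | methoxyacetylene | C#COC | intermediate
6 | 3,3‑dimethylpenta‑1,4‑dien‑1‑one (the alkylketene) | O=C=CC(C)(C)C=C | intermediate (not isolated)
7 | rac‑3‑methoxy‑4‑(2‑methylbut‑3‑en‑2‑yl)cyclobut‑2‑en‑1‑one (one enantiomer drawn) | C=CC(C)(C)[C@@H]1C(=O)C=C1OC | intermediate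
8 | (3Z)‑3‑methoxy‑5,5‑dimethylhepta‑1,3,6‑trien‑1‑one (vinylketene) | O=C=C/C(OC)=C/C(C)(C)C=C | intermediate (not isolated)
9 | rac‑3‑methoxy‑4‑[(1Z)‑1‑methoxy‑3,3‑dimethylpenta‑1,4‑dien‑1‑yl]cyclobut‑2‑en‑1‑one (one enantiomer drawn) | O=C1C=C(OC)[C@H]1/C(OC)=C/C(C)(C)C=C | intermediate (not isolated)
10 | (3E,5Z)‑3,5‑dimethoxy‑7,7‑dimethylnona‑1,3,5,8‑tetraen‑1‑one (dienylketene) | O=C=C/C(OC)=C\C(OC)=C\C(C)(C)C=C | intermediate (not isolated)
11 | rac‑3,5‑dimethoxy‑6‑(2‑methylbut‑3‑en‑2‑yl)cyclohexa‑2,4‑dien‑1‑one (one enantiomer drawn) | O=C1C=C(OC)C=C(OC)[C@@H]1C(C)(C)C=C | intermediate (not isolated)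
12 | 3,5‑dimethoxy‑2‑(2‑methylbut‑3‑en‑2‑yl)phenol | C=CC(C)(C)c1c(O)cc(OC)cc1OC | intermediate
13 | 2‑iodo‑3,5‑dimethoxy‑6‑(2‑methylbut‑3‑en‑2‑yl)phenol | C=CC(C)(C)c1c(O)c(I)c(OC)cc1OC | intermediate
14 | 1‑ethynyl‑4‑methoxybenzene | C#Cc1ccc(OC)cc1 | starting material
15 | 1‑[2‑hydroxy‑4,6‑dimethoxy‑3‑(2‑methylbut‑3‑en‑2‑yl)phenyl]‑3‑(4‑methoxyphenyl)prop‑2‑yn‑1‑one | C=CC(C)(C)c1c(O)c(C(=O)C#Cc2ccc(OC)cc2)c(OC)cc1OC | intermediate (not isolated)
16 | (2E)‑3‑(diethylamino)‑1‑[2‑hydroxy‑4,6‑dimethoxy‑3‑(2‑methylbut‑3‑en‑2‑yl)phenyl]‑3‑(4‑methoxyphenyl)prop‑2‑en‑1‑one | CCN(CC)/C(=C/C(=O)c1c(O)c(C(C)(C)C=C)c(OC)cc1OC)c1ccc(OC)cc1 | intermediate (not isolated)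
17 | 5,7‑dimethoxy‑2‑(4‑methoxyphenyl)‑8‑(2‑methylbut‑3‑en‑2‑yl)‑4H‑chromen‑4‑one | C=CC(C)(C)c1c(OC)cc(OC)c2c(=O)cc(-c3ccc(OC)cc3)oc12 | intermediate
18 | 3‑lithio‑5,7‑dimethoxy‑2‑(4‑methoxyphenyl)‑8‑(2‑methylbut‑3‑en‑2‑yl)‑4H‑chromen‑4‑one | C=CC(C)(C)c1c(OC)cc(OC)c2c(=O)c([Li])c(-c3ccc(OC)cc3)oc12 | intermediate (not isolated)
19 | dimethyl [5,7‑dimethoxy‑2‑(4‑methoxyphenyl)‑8‑(2‑methylbut‑3‑en‑2‑yl)‑4‑oxo‑4H‑chromen‑3‑yl]boronate | C=CC(C)(C)c1c(OC)cc(OC)c2c(=O)c(B(OC)OC)c(-c3ccc(OC)cc3)oc12 | intermediate (not isolated)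
20 | 3‑hydroxy‑5,7‑dimethoxy‑2‑(4‑methoxyphenyl)‑8‑(2‑methylbut‑3‑en‑2‑yl)‑4H‑chromen‑4‑one | C=CC(C)(C)c1c(OC)cc(OC)c2c(=O)c(O)c(-c3ccc(OC)cc3)oc12 | intermediate
21 | 3,5,7‑trihydroxy‑2‑(4‑hydroxyphenyl)‑8‑(2‑methylbut‑3‑en‑2‑yl)‑4H‑chromen‑4‑one | C=CC(C)(C)c1c(O)cc(O)c2c(=O)c(O)c(-c3ccc(O)cc3)oc12 | target

**Count**

Total steps: 8. Longest linear sequence: 7 (steps 1, 3, 4, 5, 6, 7, 8 from acid 1); step 2 is a one‑step side branch that feeds steps 3 and 4.

**Steps most likely to fail**

Step 4. The vinylogous‑ester cyclobutenone may open only at temperatures at which the volatile ynol ether oligomerizes or escapes, so that the slowly formed vinylketene dimerizes or acylates the product instead of being trapped. The fallback makes the same vinylketene at room temperature by 1,4‑dehydrochlorination instead of ring opening. It sets out from acid chloride 2. Acylation of the magnesium enolate of KO2CCH2CO2Me (MgCl2, Et3N, MeCN; acidic work‑up with loss of CO2) should give methyl 5,5‑dimethyl‑3‑oxohept‑6‑enoate F1. Trimethyl orthoformate with catalytic H2SO4 in methanol should convert it into methyl (2E)‑3‑methoxy‑5,5‑dimethylhepta‑2,6‑dienoate F2. NaOH in aqueous methanol then gives sodium (2E)‑3‑methoxy‑5,5‑dimethylhepta‑2,6‑dienoate F3, and oxalyl chloride in CH2Cl2 gives (2E)‑3‑methoxy‑5,5‑dimethylhepta‑2,6‑dienoyl chloride F4. Et3N removes the γ‑proton of F4 in ether at room temperature in the presence of 5, so that vinylketene 8 is formed and trapped at once as vinylcyclobutenone 9. After filtration the solution is warmed to 80–110 °C, where 9 needs no further ynol ether and passes through 10 and 11. The fallback comes back to the route at phenol 12.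

Step 8. Cleavage may stall once two or three phenoxide charges have built up, most probably before the C5 ether next to the carbonyl is reached, and long heating with thiolate may degrade ring C by addition at C2. The fallback divides the task between a chelation‑directed Lewis acid and the nucleophile. It sets out from 20: MgI2·OEt2 in THF at 60 °C, held by the C4 carbonyl, should remove only the C5 methyl group and give 3,5‑dihydroxy‑7‑methoxy‑2‑(4‑methoxyphenyl)‑8‑(2‑methylbut‑3‑en‑2‑yl)‑4H‑chromen‑4‑one F7. NaSEt in DMF then has to cleave only the two ethers para‑conjugated to the carbonyl (C7 and C4'), and the fallback comes back at target 21.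

Step 5. Iodine may enter at C6 instead of C4a, or the iodonium may attack the vinyl group and the neighbouring hydroxyl may close a dihydrofuran (iodoetherification). The fallback attaches the C4 carbon through magnesium phenoxide delivery, which can only reach the position ortho to the hydroxyl, and it also avoids the palladium carbonylation of step 6. It sets out from phenol 12. Casnati–Skattebøl ortho‑formylation (MgCl2, Et3N, paraformaldehyde, MeCN, reflux) should give 2‑hydroxy‑4,6‑dimethoxy‑3‑(2‑methylbut‑3‑en‑2‑yl)benzaldehyde F5. The lithium acetylide of 14 (n‑BuLi, 2.2 equiv, THF, −78 °C) adds to it to give rac‑1‑[2‑hydroxy‑4,6‑dimethoxy‑3‑(2‑methylbut‑3‑en‑2‑yl)phenyl]‑3‑(4‑methoxyphenyl)prop‑2‑yn‑1‑ol F6, and MnO2 in CH2Cl2 oxidizes this to the ynone. The fallback comes back at ynone 15, which is then isolated and closed with Et2NH in ethanol through 16 to flavone 17.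

**Further compounds**

F1 | step 4 | methyl 5,5‑dimethyl‑3‑oxohept‑6‑enoate | C=CC(C)(C)CC(=O)CC(=O)OC
F2 | step 4 | methyl (2E)‑3‑methoxy‑5,5‑dimethylhepta‑2,6‑dienoate | CO/C(CC(C)(C)C=C)=C/C(=O)OC
F3 | step 4 | sodium (2E)‑3‑methoxy‑5,5‑dimethylhepta‑2,6‑dienoate | [Na+].CO/C(CC(C)(C)C=C)=C/C(=O)[O-]
F4 | step 4 | (2E)‑3‑methoxy‑5,5‑dimethylhepta‑2,6‑dienoyl chloride | CO/C(CC(C)(C)C=C)=C/C(=O)Cl
F5 | step 5 | 2‑hydroxy‑4,6‑dimethoxy‑3‑(2‑methylbut‑3‑en‑2‑yl)benzaldehyde | C=CC(C)(C)c1c(O)c(C=O)c(OC)cc1OC
F6 | step 5 | rac‑1‑[2‑hydroxy‑4,6‑dimethoxy‑3‑(2‑methylbut‑3‑en‑2‑yl)phenyl]‑3‑(4‑methoxyphenyl)prop‑2‑yn‑1‑ol (one enantiomer drawn) | C=CC(C)(C)c1c(O)c([C@@H](O)C#Cc2ccc(OC)cc2)c(OC)cc1OC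
F7 | step 8 | 3,5‑dihydroxy‑7‑methoxy‑2‑(4‑methoxyphenyl)‑8‑(2‑methylbut‑3‑en‑2‑yl)‑4H‑chromen‑4‑one | C=CC(C)(C)c1c(OC)cc(O)c2c(=O)c(O)c(-c3ccc(OC)cc3)oc12
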